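**Retrosynthetic overview**
1. The side-chain ester C4'–O bond comes from an SN2 reaction with inversion between cesium (R)-mevalonate (from (R)-mevalonolactone) and the (4'S)-tosylate of the 5,8-dihydroxy-3,4-dihydroisocoumarin. The tosylate is carried from step 2 as both protecting group and leaving group.
2. The C5–OH comes from para-hydroxylation of the 8-monophenol, mirroring the oxygenase step that follows chain assembly.
3. Both rings come from one open-chain reduced heptaketide (a C14 9-oxy-3,7-dioxo-5-enoate) in one flask. The C2-to-C7 aldol and dehydration form the benzene ring first, and attack of the C9 oxygen on C1 then closes the δ-lactone.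
4. That chain is released in the flask from an (R)-2-alkyl-2,3-dihydropyran-4-one (a temporary ring that is opened again) and Chan's diene, which supplies the last two acetate units.
5. The dihydropyranone comes from a catalytic asymmetric hetero-Diels–Alder reaction of Danishefsky's diene with (S)-5-(tosyloxy)hexanal, itself made from (S)-propylene oxide and butenylmagnesium bromide.

Assumption: the sense of induction of the BINOL/Ti(OiPr)4 catalyst is taken from its allylation and Mukaiyama aldol behaviour, where (S)-BINOL gives Si-face attack on an unbranched aldehyde. If the first run shows the opposite sense, (R)-BINOL is used and nothing else changes.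

Numbering: isocoumarin numbering is used for the bicycle (C1 lactone carbonyl, C3 carbinol, C4 CH2), C1'–C5' for the side chain, and polyketide numbering C1–C14 for open-chain intermediates.

**Step 1**
Reactants: 1 (S)-propylene oxide; 2 but-3-en-1-ylmagnesium bromide
Product: 3 (2S)-hept-6-en-2-ol
Conditions: CuI (10 mol %), THF, −30 °C to 0 °C; then H2O/aq NH4Cl
Reagents that add atoms: none
Why: Copper-catalysed SN2 opening of the terminal epoxide by the Grignard reagent takes place at the unsubstituted carbon, so the C–O stereocentre of 1 passes unchanged into 3 as (S).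

**Step 2**
Reactants: 3 (2S)-hept-6-en-2-ol
Product: 4 (2S)-hept-6-en-2-yl 4-methylbenzenesulfonate
Conditions: TsCl, Et3N, DMAP (cat), CH2Cl2, 0 °C to rt
Reagents that add atoms: p-toluenesulfonyl chloride (TsCl), Cc1ccc(cc1)S(=O)(=O)Cl
Why: O-Sulfonylation leaves the C–O bond untouched (configuration retained) and installs one group that protects the hydroxyl through steps 3 to 7 and serves as the leaving group in step 8.

**Step 3**
Reactants: 4 (2S)-hept-6-en-2-yl 4-methylbenzenesulfonate
Product: 6 (2S)-6-oxohexan-2-yl 4-methylbenzenesulfonate [(5S)-5-(tosyloxy)hexanal], via secondary ozonide 5 (not isolated)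
Conditions: O3, CH2Cl2, −78 °C; then Me2S, −78 °C to rt
Reagents that add atoms: ozone, [O-][O+]=O
Why: Ozonolysis with reductive work-up (Criegee mechanism) cleaves only the terminal alkene, because the electron-poor tosyl arene and the sulfonate ester are inert at −78 °C.

**Step 4**
Reactants: 6 (5S)-5-(tosyloxy)hexanal; 7 Danishefsky's diene [(E)-1-methoxy-3-(trimethylsilyloxy)buta-1,3-diene]
Product: 9 (2R)-2-[(4S)-4-(tosyloxy)pentyl]-2,3-dihydro-4H-pyran-4-one, via silylated Mukaiyama aldol adduct 8 (not isolated)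
Conditions: (S)-BINOL (20 mol %), Ti(OiPr)4 (10 mol %), CF3CO2H (0.3 mol %), 4 Å MS, Et2O, −20 °C; then CF3CO2H (cat), CH2Cl2, 0 °C
Reagents that add atoms: none
Why: This is a catalytic asymmetric hetero-Diels–Alder reaction run in its stepwise Mukaiyama aldol/cyclocondensation form, in which the (S)-BINOL titanium complex blocks the Re face of the aldehyde so that the diene terminus adds to the Si face and sets the future C3 as (R), after which acid closes the vinylogous ester with loss of the methoxy and silyl groups.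

**Step 5**
Reactants: 10 methyl acetoacetate
Product: 11 Chan's diene [1-methoxy-1,3-bis(trimethylsilyloxy)buta-1,3-diene]
Conditions: TMSOTf (2.1 equiv), Et3N (2.4 equiv), Et2O, 0 °C to rt; used after removal of the salt layer
Reagents that add atoms: trimethylsilyl triflate (TMSOTf), C[Si](C)(C)OS(=O)(=O)C(F)(F)F
Why: Double soft enolisation and O-silylation of the β-keto ester gives the 1,3-bis(silyl enol ether), a masked acetoacetate dianion that stands for the last two acetate units of the chain.

**Step 6**
Reactants: 9 (2R)-2-[(4S)-4-(tosyloxy)pentyl]-2,3-dihydro-4H-pyran-4-one; 11 Chan's diene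
Product: 15 (3R)-8-hydroxy-3-[(4S)-4-(tosyloxy)pentyl]-3,4-dihydroisocoumarin, via trans-dihydropyran bis-silyl adduct 12 (not isolated), via open-chain bis-silyl enone 13 (not isolated), via hydroxy salicylate ester 14 (not isolated)
Conditions: TMSOTf (1.5 equiv), CH2Cl2, −78 °C; 11 (1.5 equiv), −78 °C to 0 °C, 3 h; then Et3N (5 equiv), MeOH, 0 °C to rt, 12 h; then 1 M HCl
Reagents that add atoms: none
Why: Proposed new method: TMSOTf O-silylates the vinylogous ester 9 to a cyclic oxocarbenium ion that the terminal carbon of 11 attacks axially at C6 (vinylogous Mukaiyama–Michael addition) to give 12; the ring C6–O bond of 12 is then allylic to a silyl enol ether and ionises under TMSOTf just as the alkoxy group of a Danishefsky-diene adduct does, which opens the pyran regiospecifically to the linear C14 chain 13 without ever breaking the C–O bond at the (R)-carbinol carbon; Et3N/MeOH frees the β-keto ester, whose C2 adds to the C7 ketone (the aldol used by the polyketide synthase), loss of water and tautomerisation give salicylate 14, and the liberated C9 hydroxyl closes the δ-lactone on the methyl ester; the closest known reaction types are the Chan–Brownbridge [3+3] cycloaromatisation of 1,3-bis(silyl enol ethers) with β-alkoxy enones and the domino retro-Michael/aldol/lactonisation of the chromone adducts of such dienes, the new element being an alkoxide rather than a phenoxide as the internal leaving group.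

**Step 7**
Reactants: 15 (3R)-8-hydroxy-3-[(4S)-4-(tosyloxy)pentyl]-3,4-dihydroisocoumarin
Product: 17 (3R)-5,8-dihydroxy-3-[(4S)-4-(tosyloxy)pentyl]-3,4-dihydroisocoumarin, via para-quinone 16 (not isolated)
Conditions: PhI(OCOCF3)2 (2.2 equiv), MeCN–H2O 2:1, 0 °C, 30 min; then sat aq Na2S2O4, EtOAc, rt, 10 min
Reagents that add atoms: water, O
Why: Oxidation of a para-unsubstituted phenol by the trivalent iodine reagent lets water attack the free position para to the 8-OH, the hydroquinone formed is oxidised on to quinone 16 by the second equivalent, and dithionite reduces it back, so the net result is the oxygenase-type para-hydroxylation with no stereocentre, sulfonate or lactone touched.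

**Step 8**
Reactants: 17 (3R)-5,8-dihydroxy-3-[(4S)-4-(tosyloxy)pentyl]-3,4-dihydroisocoumarin; 18 (R)-mevalonolactone
Product: 20 target CNP0591388.1 [(2R)-5-[(3R)-5,8-dihydroxy-1-oxo-3,4-dihydro-1H-isochromen-3-yl]pentan-2-yl (3R)-3,5-dihydroxy-3-methylpentanoate], via cesium (R)-mevalonate 19 (not isolated)
Conditions: 18 (2.0 equiv), CsOH·H2O (1.95 equiv), MeOH–H2O, rt, evaporate and dry by toluene azeotrope; then 17, DMF, 45 °C, Ar, 24 h; pH 6 phosphate buffer work-up
Reagents that add atoms: cesium hydroxide, [Cs+].[OH-]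
Why: SN2 O-alkylation of a cesium carboxylate by the unhindered secondary tosylate proceeds with clean inversion, (S) to (R) at C4'; it is irreversible, so it bypasses the unfavourable lactone/hydroxy-ester equilibrium; it needs no protection, because the neutral alcohols and phenols are far weaker nucleophiles than the carboxylate; and it leaves the (R) tertiary carbinol of 18 untouched.

**Compound list**
1 | (S)-propylene oxide | C[C@H]1CO1 | starting material
2 | but-3-en-1-ylmagnesium bromide | C=CCC[Mg]Br | starting material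
3 | (2S)-hept-6-en-2-ol | C[C@H](O)CCCC=C | intermediate
4 | (2S)-hept-6-en-2-yl 4-methylbenzenesulfonate | C[C@H](OS(=O)(=O)c1ccc(C)cc1)CCCC=C | intermediate
5 | (2S)-5-(1,2,4-trioxolan-3-yl)pentan-2-yl 4-methylbenzenesulfonate (secondary ozonide, both epimers at the trioxolane carbon) | C[C@H](OS(=O)(=O)c1ccc(C)cc1)CCCC1OCOO1 | intermediate
6 | (2S)-6-oxohexan-2-yl 4-methylbenzenesulfonate | C[C@H](OS(=O)(=O)c1ccc(C)cc1)CCCC=O | intermediate
7 | Danishefsky's diene, (E)-1-methoxy-3-(trimethylsilyloxy)buta-1,3-diene | CO/C=C/C(=C)O[Si](C)(C)C | starting material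
8 | (1E,5R,9S)-1-methoxy-9-(tosyloxy)-5-(trimethylsilyloxy)dec-1-en-3-one | CO/C=C/C(=O)C[C@H](O[Si](C)(C)C)CCC[C@H](C)OS(=O)(=O)c1ccc(C)cc1 | intermediate
9 | (2R)-2-[(4S)-4-(tosyloxy)pentyl]-2,3-dihydro-4H-pyran-4-one | O=C1C=CO[C@H](CCC[C@H](C)OS(=O)(=O)c2ccc(C)cc2)C1 | intermediate
10 | methyl acetoacetate | COC(=O)CC(C)=O | starting material
11 | Chan's diene, 1-methoxy-1,3-bis(trimethylsilyloxy)buta-1,3-diene (E/Z mixture) | COC(O[Si](C)(C)C)=CC(=C)O[Si](C)(C)C | intermediate
12 | methyl 4-{(2R,6R)-6-[(4S)-4-(tosyloxy)pentyl]-4-(trimethylsilyloxy)-5,6-dihydro-2H-pyran-2-yl}-3-(trimethylsilyloxy)but-2-enoate (2,6-trans; enol ether E/Z) | COC(=O)C=C(O[Si](C)(C)C)C[C@@H]1C=C(O[Si](C)(C)C)C[C@@H](CCC[C@H](C)OS(=O)(=O)c2ccc(C)cc2)O1 | intermediate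
13 | methyl (5E,9R,13S)-7-oxo-13-(tosyloxy)-3,9-bis(trimethylsilyloxy)tetradeca-2,5-dienoate (C2 enol ether E/Z) | COC(=O)C=C(O[Si](C)(C)C)C/C=C/C(=O)C[C@H](O[Si](C)(C)C)CCC[C@H](C)OS(=O)(=O)c1ccc(C)cc1 | intermediate
14 | methyl 2-hydroxy-6-[(2R,6S)-2-hydroxy-6-(tosyloxy)heptyl]benzoate | COC(=O)c1c(O)cccc1C[C@H](O)CCC[C@H](C)OS(=O)(=O)c1ccc(C)cc1 | intermediate
15 | (3R)-8-hydroxy-3-[(4S)-4-(tosyloxy)pentyl]-3,4-dihydroisocoumarin | C[C@@H](CCC[C@@H]1Cc2cccc(O)c2C(=O)O1)OS(=O)(=O)c1ccc(C)cc1 | intermediate
16 | (3R)-3-[(4S)-4-(tosyloxy)pentyl]-3,4-dihydro-1H-isochromene-1,5,8-trione | C[C@@H](CCC[C@@H]1CC2=C(C(=O)C=CC2=O)C(=O)O1)OS(=O)(=O)c1ccc(C)cc1 | intermediate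
17 | (3R)-5,8-dihydroxy-3-[(4S)-4-(tosyloxy)pentyl]-3,4-dihydroisocoumarin | C[C@@H](CCC[C@@H]1Cc2c(O)ccc(O)c2C(=O)O1)OS(=O)(=O)c1ccc(C)cc1 | intermediate
18 | (R)-mevalonolactone | C[C@@]1(O)CCOC(=O)C1 | starting material
19 | cesium (3R)-3,5-dihydroxy-3-methylpentanoate | C[C@@](O)(CCO)CC(=O)[O-].[Cs+] | intermediate
20 | (2R)-5-[(3R)-5,8-dihydroxy-1-oxo-3,4-dihydro-1H-isochromen-3-yl]pentan-2-yl (3R)-3,5-dihydroxy-3-methylpentanoate | C[C@H](CCC[C@@H]1Cc2c(O)ccc(O)c2C(=O)O1)OC(=O)C[C@](C)(O)CCO | target

**Step count**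
- Total steps: 8.
- Longest linear sequence: 7 (steps 1, 2, 3, 4, 6, 7, 8). Step 5 is a one-step side branch.

**Three steps most likely to fail**

**Step 6.** The pyran may stay closed, or under base it may open at the wrong C–O bond, which would erode C3 or give a 6-alkenylsalicylate.

The fallback sets out from 8 and comes back at 13. Step 4 is stopped before the acid treatment and 8 is isolated on Et3N-deactivated silica. This acyclic β-methoxy enone is treated with 11 and TMSOTf in CH2Cl2 at −78 °C, which is the established [3+3] mode in which methoxide, not the C9 oxygen, is the leaving group. Conjugate addition gives methyl (9R,13S)-5-methoxy-13-(tosyloxy)-3,7,9-tris(trimethylsilyloxy)tetradeca-2,6-dienoate F1. F1 expels its methoxy group to give 13, and the Et3N/MeOH stage of step 6 then follows unchanged.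

**Step 7.** The hydrogen-bonded, electron-poor salicylate may oxidise slowly, or the acylquinone 16 may be consumed by water.

The fallback sets out from 9 and comes back at 17. It places the oxygen on the electron-rich enol-ether carbon before the arene exists.
- DMDO in acetone–MeOH at 0 °C converts 9 into (2R)-5-hydroxy-6-methoxy-2-[(4S)-4-(tosyloxy)pentyl]tetrahydro-4H-pyran-4-one F2.
- Ac2O, Et3N and DMAP acetylate F2 and eliminate methanol (E1cB) to give (2R)-4-oxo-2-[(4S)-4-(tosyloxy)pentyl]-3,4-dihydro-2H-pyran-5-yl acetate F3.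
- The conditions of step 6 with 11 turn F3 into (3R)-8-hydroxy-1-oxo-3-[(4S)-4-(tosyloxy)pentyl]-3,4-dihydro-1H-isochromen-5-yl acetate F4.
- Catalytic K2CO3 in MeOH at 0 °C removes the aryl acetate from F4 to give 17.

**Step 8.** E2 elimination may compete, or the freshly formed δ-hydroxy ester may re-lactonise under the mildly basic conditions and expel the side-chain alcohol.

The fallback sets out from 19 (with 17 as partner) and comes back at 20. It blocks the primary hydroxyl during the displacement.
- TBSCl (2.2 equiv) and imidazole in DMF convert 19 into tert-butyldimethylsilyl (3R)-5-(tert-butyldimethylsilyloxy)-3-hydroxy-3-methylpentanoate F5.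
- Cs2CO3 in aqueous MeOH cleaves only the silyl ester of F5 to give cesium (3R)-5-(tert-butyldimethylsilyloxy)-3-hydroxy-3-methylpentanoate F6.
- F6 displaces the tosylate of 17 in DMF at 45 °C to give the 5-O-TBS ether of the target F7.
- HF·pyridine in THF at 0 °C releases 20 from F7.

**Further compounds**
F1 | step 6 | methyl (9R,13S)-5-methoxy-13-(tosyloxy)-3,7,9-tris(trimethylsilyloxy)tetradeca-2,6-dienoate (mixture at C5 and at both enol ethers) | COC(=O)C=C(O[Si](C)(C)C)CC(OC)C=C(O[Si](C)(C)C)C[C@H](O[Si](C)(C)C)CCC[C@H](C)OS(=O)(=O)c1ccc(C)cc1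
F2 | step 7 | (2R)-5-hydroxy-6-methoxy-2-[(4S)-4-(tosyloxy)pentyl]tetrahydro-4H-pyran-4-one (mixture at C5 and C6) | COC1O[C@H](CCC[C@H](C)OS(=O)(=O)c2ccc(C)cc2)CC(=O)C1O
F3 | step 7 | (2R)-4-oxo-2-[(4S)-4-(tosyloxy)pentyl]-3,4-dihydro-2H-pyran-5-yl acetate | CC(=O)OC1=CO[C@H](CCC[C@H](C)OS(=O)(=O)c2ccc(C)cc2)CC1=O
F4 | step 7 | (3R)-8-hydroxy-1-oxo-3-[(4S)-4-(tosyloxy)pentyl]-3,4-dihydro-1H-isochromen-5-yl acetate | C[C@@H](CCC[C@@H]1Cc2c(OC(C)=O)ccc(O)c2C(=O)O1)OS(=O)(=O)c1ccc(C)cc1
F5 | step 8 | tert-butyldimethylsilyl (3R)-5-(tert-butyldimethylsilyloxy)-3-hydroxy-3-methylpentanoate | C[C@@](O)(CCO[Si](C)(C)C(C)(C)C)CC(=O)O[Si](C)(C)C(C)(C)C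
F6 | step 8 | cesium (3R)-5-(tert-butyldimethylsilyloxy)-3-hydroxy-3-methylpentanoate | C[C@@](O)(CCO[Si](C)(C)C(C)(C)C)CC(=O)[O-].[Cs+]
F7 | step 8 | (2R)-5-[(3R)-5,8-dihydroxy-1-oxo-3,4-dihydro-1H-isochromen-3-yl]pentan-2-yl (3R)-5-(tert-butyldimethylsilyloxy)-3-hydroxy-3-methylpentanoate | C[C@H](CCC[C@@H]1Cc2c(O)ccc(O)c2C(=O)O1)OC(=O)C[C@](C)(O)CCO[Si](C)(C)C(C)(C)C
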